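The route rests on reading the CH2–CH2 tether between C3 of the central ring A and C1 of the 3-hydroxyphenyl ring C as a reduced ethyne. Each tether carbon sits on an aryl carbon, so both aryl–C bonds can be traced back to two aryl halides and acetylene. In one flask the ring-A bromide is alkynylated with trimethylsilylacetylene, the silyl cap is removed and the freed alkyne is arylated with a ring-C iodide. The precursor is the benzyl-protected diarylmethane (rings A and B already joined) with bromine at the bridge position C3. One hydrogenation then saturates the alkyne and frees all three phenols.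

Key step: step 7

Remark on the chemistry: the target has no stereocentre, stereoaxis or stereogenic double bond. It is achiral, so no enantiomer has to be selected. The racemic diaryl carbinol met on the way loses its stereocentre in the deoxygenation that follows it.

Ring labels: ring A is the central ring, numbered as a phenol (C1 OH, C2 CH2Ar, C3 CH2CH2Ar, C5 OMe). Ring B is the 4-hydroxyphenyl ring and ring C is the 3-hydroxyphenyl ring.

Step 1
Reactants: 1 1-bromo-3,5-dimethoxybenzene
Product: 3 2-bromo-4,6-dimethoxybenzaldehyde, via aryl iminium chloride 2 (not isolated)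
Conditions: POCl3, DMF, 0 → 95 °C; then ice-water
Reagents that add atoms: N,N-dimethylformamide CN(C)C=O (formyl carbon); water O (carbonyl oxygen)
Why: Vilsmeier–Haack formylation, in which the chloroiminium electrophile attacks C2 (equivalent to C6), para to one methoxy group and ortho to the other, rather than the position squeezed between both methoxy groups (the established orientation for 5-substituted 1,3-dimethoxybenzenes), and water then hydrolyses iminium 2 to the aldehyde.

Step 2
Reactants: 3 2-bromo-4,6-dimethoxybenzaldehyde
Product: 4 2-bromo-6-hydroxy-4-methoxybenzaldehyde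
Conditions: BCl3, CH2Cl2, −78 °C → rt; then H2O
Reagents that add atoms: none
Why: Chelation-directed Lewis-acid ether cleavage, in which BCl3 binds the carbonyl oxygen and the adjacent C6 methoxy oxygen in a six-membered chelate so that chloride removes only that methyl group, while the unchelated C4 methoxy group and the aryl bromide stay intact.

Step 3
Reactants: 4 2-bromo-6-hydroxy-4-methoxybenzaldehyde
Product: 5 2-(benzyloxy)-6-bromo-4-methoxybenzaldehyde
Conditions: BnBr, K2CO3, DMF, 50 °C
Reagents that add atoms: benzyl bromide BrCc1ccccc1
Why: Williamson ether synthesis, in which carbonate deprotonates the acidic, hydrogen-bonded salicylaldehyde-type phenol in a dipolar aprotic solvent and the phenoxide displaces bromide by SN2, nothing else in 4 being nucleophilic.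

Step 4
Reactants: 5 2-(benzyloxy)-6-bromo-4-methoxybenzaldehyde, 6 1-(benzyloxy)-4-bromobenzene
Product: 8 [2-(benzyloxy)-6-bromo-4-methoxyphenyl][4-(benzyloxy)phenyl]methanol (racemic), via Grignard reagent 7 (not isolated)
Conditions: 6, Mg, I2 (cat.), THF, reflux; then 5, THF, 0 °C → rt; aq NH4Cl
Reagents that add atoms: none
Why: Grignard addition, in which aryl Grignard 7 (no β-hydrogen, so no carbonyl reduction) adds to the aldehyde far faster than it could exchange with the aryl bromide at 0 °C, giving the carbinol as a racemate whose stereocentre is removed in step 5.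

Step 5
Reactants: 8 [2-(benzyloxy)-6-bromo-4-methoxyphenyl][4-(benzyloxy)phenyl]methanol
Product: 9 1-(benzyloxy)-3-bromo-2-[4-(benzyloxy)benzyl]-5-methoxybenzene
Conditions: Et3SiH, TFA (added last), CH2Cl2, −10 → 0 °C
Reagents that add atoms: none
Why: Ionic hydrogenation (silane/acid deoxygenation), in which TFA ionises the carbinol to a benzhydryl cation stabilised by the ortho and para oxygen substituents of ring A and the para-benzyloxy group of ring B, and the Et3SiH already present delivers hydride before the aryl benzyl ethers, which tolerate cold TFA, can be touched.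

Step 6
Reactants: 10 3-iodophenol
Product: 11 1-(benzyloxy)-3-iodobenzene
Conditions: BnBr, K2CO3, acetone, reflux
Reagents that add atoms: benzyl bromide BrCc1ccccc1
Why: Williamson ether synthesis of a simple phenol with benzyl bromide, to which the aryl iodide is inert.

Step 7
Reactants: 9 1-(benzyloxy)-3-bromo-2-[4-(benzyloxy)benzyl]-5-methoxybenzene, 12 trimethylsilylacetylene, 11 1-(benzyloxy)-3-iodobenzene
Product: 15 1-(benzyloxy)-2-[4-(benzyloxy)benzyl]-3-{[3-(benzyloxy)phenyl]ethynyl}-5-methoxybenzene, via silyl alkyne 13 (not isolated), via terminal alkyne 14 (not isolated)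
Conditions: 9, 12, Pd(PhCN)2Cl2 (3 mol %), [HP(t-Bu)3]BF4 (6 mol %), CuI (2 mol %), i-Pr2NH, 1,4-dioxane, Ar, rt → 45 °C (sealed); Ar sweep to expel excess 12; then 11, TBAF (THF), rt → 40 °C
Reagents that add atoms: none
Why: Two Sonogashira cycles run back to back on one C2 unit: Pd(0)/P(t-Bu)3 inserts into the C3–Br bond of 9, the copper acetylide of 12 transmetalates and reductive elimination gives silyl alkyne 13, after which fluoride strips silicon to release 14, which enters the second cycle with the far more reactive iodide 11. The closest known reaction type is the one-pot Sonogashira/desilylation/Sonogashira assembly of unsymmetrical diarylalkynes from trimethylsilylacetylene, and mild alkynylation of ortho-substituted aryl bromides with the Pd/P(t-Bu)3/CuI system is established. No ring is closed and no stereocentre is created. The selectivity needed is cross-assembly over homo-assembly: the SiMe3 cap leaves only one C–H end free in the first stage, the bromide is consumed before any iodide is present, and unreacted volatile 12 is swept out before fluoride is added, so neither symmetrical diarylalkyne can build up. Fluoride-triggered release keeps the concentration of 14 low under strict exclusion of oxygen, which holds back Glaser dimerisation. The C–Br carbon of 9 is meta to both oxygen substituents and has a single ortho neighbour (the benzyl CH2), so oxidative addition is retarded only sterically, and the benzyl ethers, the methyl ether and the diarylmethane CH2 are inert to the conditions.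

Step 8
Reactants: 15 1-(benzyloxy)-2-[4-(benzyloxy)benzyl]-3-{[3-(benzyloxy)phenyl]ethynyl}-5-methoxybenzene
Product: 16 IN1159, 3-[2-(3-hydroxyphenyl)ethyl]-2-(4-hydroxybenzyl)-5-methoxyphenol
Conditions: H2 (balloon), 10 % Pd/C, EtOAc/MeOH, rt
Reagents that add atoms: none
Why: Heterogeneous catalytic hydrogenation and hydrogenolysis, in which Pd/C adds two equivalents of H2 to the diarylalkyne and cleaves the three benzylic C–O bonds, whereas the aryl methyl ether, the diarylmethane C–C bonds and the phenol rings are not attacked under these mild conditions, so the achiral target is released in one operation.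

Compound list
1 | 1-bromo-3,5-dimethoxybenzene | COc1cc(Br)cc(OC)c1 | starting material
2 | (2-bromo-4,6-dimethoxybenzylidene)dimethyliminium chloride | COc1cc(Br)c(C=[N+](C)C)c(OC)c1.[Cl-] | intermediate (not isolated)
3 | 2-bromo-4,6-dimethoxybenzaldehyde | COc1cc(Br)c(C=O)c(OC)c1 | intermediate
4 | 2-bromo-6-hydroxy-4-methoxybenzaldehyde | COc1cc(O)c(C=O)c(Br)c1 | intermediate
5 | 2-(benzyloxy)-6-bromo-4-methoxybenzaldehyde | COc1cc(Br)c(C=O)c(OCc2ccccc2)c1 | intermediate
6 | 1-(benzyloxy)-4-bromobenzene | Brc1ccc(OCc2ccccc2)cc1 | starting material
7 | 4-(benzyloxy)phenylmagnesium bromide | Br[Mg]c1ccc(OCc2ccccc2)cc1 | intermediate (not isolated)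
8 | [2-(benzyloxy)-6-bromo-4-methoxyphenyl][4-(benzyloxy)phenyl]methanol, racemic | COc1cc(Br)c(C(O)c2ccc(OCc3ccccc3)cc2)c(OCc2ccccc2)c1 | intermediate
9 | 1-(benzyloxy)-3-bromo-2-[4-(benzyloxy)benzyl]-5-methoxybenzene | COc1cc(Br)c(Cc2ccc(OCc3ccccc3)cc2)c(OCc2ccccc2)c1 | intermediate
10 | 3-iodophenol | Oc1cccc(I)c1 | starting material
11 | 1-(benzyloxy)-3-iodobenzene | Ic1cccc(OCc2ccccc2)c1 | intermediate
12 | trimethylsilylacetylene | C#C[Si](C)(C)C | starting material
13 | ({3-(benzyloxy)-2-[4-(benzyloxy)benzyl]-5-methoxyphenyl}ethynyl)trimethylsilane | COc1cc(C#C[Si](C)(C)C)c(Cc2ccc(OCc3ccccc3)cc2)c(OCc2ccccc2)c1 | intermediate (not isolated)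
14 | 1-(benzyloxy)-2-[4-(benzyloxy)benzyl]-3-ethynyl-5-methoxybenzene | COc1cc(C#C)c(Cc2ccc(OCc3ccccc3)cc2)c(OCc2ccccc2)c1 | intermediate (not isolated)
15 | 1-(benzyloxy)-2-[4-(benzyloxy)benzyl]-3-{[3-(benzyloxy)phenyl]ethynyl}-5-methoxybenzene | COc1cc(C#Cc2cccc(OCc3ccccc3)c2)c(Cc2ccc(OCc3ccccc3)cc2)c(OCc2ccccc2)c1 | intermediate
16 | IN1159, 3-[2-(3-hydroxyphenyl)ethyl]-2-(4-hydroxybenzyl)-5-methoxyphenol (achiral) | COc1cc(O)c(Cc2ccc(O)cc2)c(CCc2cccc(O)c2)c1 | target

Total step count: 8. Longest linear sequence: 7 (steps 1–5, 7, 8). Step 6 is a one-step side branch.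

Steps most likely to fail

1. Step 7.
- What may go wrong: slow oxidative addition at the ortho-benzylated C–Br bond, premature loss of silicon during the first stage, or, in the second stage, oxidative alkyne dimerisation and consumption of the iodide by residual silylacetylene.
- Fallback (sets out from 9, comes back at 14): the first aryl–C(sp) bond is made without palladium. Bromine–lithium exchange of 9 (n-BuLi, THF, −78 °C) followed by a DMF quench should give 3-(benzyloxy)-2-[4-(benzyloxy)benzyl]-5-methoxybenzaldehyde F1. Ohira–Bestmann homologation (dimethyl (1-diazo-2-oxopropyl)phosphonate, K2CO3, MeOH/THF, rt) converts it into terminal alkyne 14, now isolated and purified. An ordinary two-component Sonogashira coupling of 14 with iodide 11 (PdCl2(PPh3)2, CuI, Et3N, THF, rt) then leads to 15.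

2. Step 5.
- What may go wrong: acid-induced loss of a benzyl ether from the strongly stabilised cation, or Friedel–Crafts self-alkylation of the electron-rich rings in competition with hydride transfer.
- Fallback (sets out from 5, comes back at 9, bypassing steps 4 and 5): the diarylmethane is made by C(sp3)–C(sp2) coupling, so no benzhydryl cation is ever generated in acid. NaBH4 (MeOH/THF, 0 °C) should reduce 5 to [2-(benzyloxy)-6-bromo-4-methoxyphenyl]methanol F2. MsCl/Et3N (CH2Cl2, 0 °C), where the labile mesylate collapses to the chloride in situ, gives 1-(benzyloxy)-3-bromo-2-(chloromethyl)-5-methoxybenzene F3, used crude. Copper-catalysed cross-coupling of F3 with Grignard reagent 7 (Li2CuCl4 cat., THF, −20 → 0 °C), to which the aryl bromide is inert, delivers 9.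

3. Step 8.
- What may go wrong: stalling of the hydrogenolysis through poisoning of the palladium surface by traces of iodide, copper or phosphine carried over from step 7, or incomplete cleavage of the crowded ring-A benzyl ether.
- Fallback (sets out from 15, comes back at 16): saturation and deprotection are separated and both are done without a heterogeneous catalyst. Diimide generated from p-toluenesulfonyl hydrazide and NaOAc (DME/H2O, reflux, excess reagent) should reduce the alkyne to 1-(benzyloxy)-2-[4-(benzyloxy)benzyl]-3-{2-[3-(benzyloxy)phenyl]ethyl}-5-methoxybenzene F4. BCl3 with pentamethylbenzene as cation scavenger (CH2Cl2, −78 °C) then removes the three benzyl groups while the unchelated aryl methyl ether survives, giving 16.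

Further compounds
F1 | step 7 | 3-(benzyloxy)-2-[4-(benzyloxy)benzyl]-5-methoxybenzaldehyde | COc1cc(C=O)c(Cc2ccc(OCc3ccccc3)cc2)c(OCc2ccccc2)c1
F2 | step 5 | [2-(benzyloxy)-6-bromo-4-methoxyphenyl]methanol | COc1cc(Br)c(CO)c(OCc2ccccc2)c1
F3 | step 5 | 1-(benzyloxy)-3-bromo-2-(chloromethyl)-5-methoxybenzene | COc1cc(Br)c(CCl)c(OCc2ccccc2)c1
F4 | step 8 | 1-(benzyloxy)-2-[4-(benzyloxy)benzyl]-3-{2-[3-(benzyloxy)phenyl]ethyl}-5-methoxybenzene | COc1cc(CCc2cccc(OCc3ccccc3)c2)c(Cc2ccc(OCc3ccccc3)cc2)c(OCc2ccccc2)c1
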